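The numbers in the tables were generated by integration from invented constants, noise included.

| flask | Z | Q | X | remark | time |
|---|---|---|---|---|---|
| north-east | 11 mM | 11 mM | 0.91 mM (held) | run made earlier |  |
| north | 44 mM | 44 mM | 0.91 mM (held) | run made earlier |  |
| flask | 22 mM | 22 mM | 0.91 mM (held) |  | 4.0 d |

- north-east (time / d: Z / %, Q / %): 0.833: 34.9, 49.2; 1.67: 23.0, 49.8; 2.50: 16.5, 48.8; 3.00: 13.1, 48.6; 4.00: 8.4, 47.6
- north (time / d: Z / %, Q / %): 0.333: 43.7, 50.2; 1.04: 33.8, 50.2; 1.67: 25.8, 49.8; 3.00: 13.4, 48.7; 4.00: 9.3, 48.1

(scatter of a reading: 0.5 percentage points)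

- part of the Z and Q charged together that has reacted at 4.0 d
- excess of L over G in the product at 4.0 d
- excess of Q over Z among what is left of the two at 4.0 d

- J is single-handed; Z and Q are mirror images of each other, charged as a racemate, each of them at the stated concentration
- at the start none of J is dissolved
- the numbers in the tables scatter by 0.5 percentage points (one standard deviation)
- steps that have been proposed: J -> D; J <-> E; X <-> J; J + Z -> L; J + Q -> G
- an excess is the difference of the two amounts in percent of their sum
- an excess is below zero if the other one leads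
- the handed part of J does not stay in what it makes, so the products of the two hands are mirror images too

I begin with an easy step, the last Z reading of each earlier run, which gives a first-order constant, ln(Z at the start / Z at the end)/t:

k at 11 mM: 0.446 d⁻¹; k at 44 mM: 0.421 d⁻¹

The charge moves this constant so little that I let X <-> J keep pace and hold [J] steady, which makes each hand pseudo-first-order. For the flask at 22 mM I take the mean:

kZ = 0.433 d⁻¹, so Z = 8.84% and L = 41.2%

The mean end reading of Q then gives G = 2.15% and eP = 90.1%. G is the weak link, since it rests on two readings with a scatter of 0.5 percentage points, so I reforge it from the mean fall of Q at 3.00 d and 4.00 d, fitted through the start: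

kQ = 0.0101 d⁻¹, s = kZ/kQ = 42.8

This s, the selectivity factor, the constant of Z over the constant of Q, is what I carry, as [J] cancels from it. With it:

Q = 48.0%, c = 43.2%, eP = 90.7%, eS = 68.9%

The forecast gives c 43.3% (42% to 44.8%), eP 90.8% (86.5% to 94%) and eS 69.3% (66.5% to 72%), on the ground that “J is held nearly steady by the gas”.

The flask gives c 43.0%, eP 92.9% and eS 70.1%, inside those ranges.

    J → D (k = 0.00810 h⁻¹)
    J ⇌ E (K = 670, k = 0.0650 h⁻¹)
    X ⇌ J, rate k3*(csat - [J]) (kL = 8.20 h⁻¹)
    J + Z → L (k = 21.0 M⁻¹ h⁻¹)
    J + Q → G (k = 0.370 M⁻¹ h⁻¹)

In the flask at 4.00 d, Z at 8.53% and s put Q at 48.0%, beside the 48.5% it holds. The length of the run is the largest single effect on the excess of L. In the same flask run ten times as long, Z stands at 0%, kZ/s puts Q at 33.4% where that run holds 36.3%, and the excess of L is 57.1% instead of 92.9%.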